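**Plan**

1. Numbering: cyclohexene C1 (bears the ketone carbon C7) to C6 (bears phenyl); ring A is C1′–C6′ with OMe at C2′ and OH at C4′ and C6′.
2. Retrosynthesis: with C7 as a silyl-protected carbinol and the phenols masked as allyl ethers, ring A is cut at C1′–C6′, C2′–C3′ and C5′–C6′ into a methoxyalkyne (C1′, C2′) and a 3-allyloxycyclobutenone (C3′–C6′). Then C7–C1′ is cut (acetylide + aldehyde), then C1–C2 and C5–C6 (Diels–Alder of cinnamaldehyde and myrcene).
3. Enabling feature: ring A is a phloroglucinol with three differentiated oxygens. An alkoxyalkyne supplies C1′ and C2′–OMe; the vinylketene from a 3-alkoxycyclobutenone supplies C6′–OH (ketene carbon) and C4′–O (enol ether oxygen).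
4. Forward order: cyclohexene ring (step 1), C7–C1′ bond and silylation (steps 2–3), cyclobutenone partner (step 4), ring A by benzannulation (step 5), then allylation, desilylation, oxidation and deallylation (steps 6–9).
5. Stereochemistry: C1 and C6 both arise in step 1 (trans from the E-enal, absolute sense from the (R)-diarylprolinol silyl ether); the C7 carbinol centre is transient and is erased in step 8.

Key step: step 5

Assumption: the absolute sense of step 1 is assigned from the usual face-shielding model of diarylprolinol silyl ether iminium ions ((R)-catalyst giving (1R,6R)); the C7 carbinol is carried as an epimer mixture because step 8 removes that centre.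

**Route**

Step 1
Reactants: 1 (E)-cinnamaldehyde; 2 myrcene
Product: 3 (1R,6R)-4-(4-methylpent-3-en-1-yl)-6-phenylcyclohex-3-ene-1-carbaldehyde
Conditions: (R)-2-{bis[3,5-bis(trifluoromethyl)phenyl][(trimethylsilyl)oxy]methyl}pyrrolidine (10 mol%), CF3CO2H (20 mol%), 2 (3 equiv), toluene, rt
Reagents that add atoms: none
Why: Iminium-ion organocatalytic Diels–Alder reaction, in which the 2-substituted diene should add with "para" orientation (C1–CHO 1,4 to the side chain), the E-enal fixes the trans C1/C6 relationship, and the diaryl(silyloxy)methyl group shields one face of the s-trans E-iminium ion so that both centres should arise as (1R,6R).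

Step 2
Reactants: 3 (1R,6R)-4-(4-methylpent-3-en-1-yl)-6-phenylcyclohex-3-ene-1-carbaldehyde; 4 chloroacetaldehyde dimethyl acetal
Product: 6 3-methoxy-1-[(1R,6R)-4-(4-methylpent-3-en-1-yl)-6-phenylcyclohex-3-en-1-yl]prop-2-yn-1-ol (both C7 epimers), via lithium methoxyacetylide 5 (not isolated)
Conditions: 4 (1.5 equiv), LiNEt2 (4.5 equiv, from Et2NH and n-BuLi), THF, 0 °C; then 3, −78 °C; aq. NaHCO3
Reagents that add atoms: none
Why: Threefold base-induced elimination from 4 gives the lithium alkoxyacetylide, whose 1,2-addition to the aldehyde at −78 °C should outrun enolisation; the carbinol centre forms under Felkin–Anh control as an epimer mixture, which is immaterial because C7 is later oxidised.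

Step 3
Reactants: 6 3-methoxy-1-[(1R,6R)-4-(4-methylpent-3-en-1-yl)-6-phenylcyclohex-3-en-1-yl]prop-2-yn-1-ol
Product: 7 triisopropyl({3-methoxy-1-[(1R,6R)-4-(4-methylpent-3-en-1-yl)-6-phenylcyclohex-3-en-1-yl]prop-2-yn-1-yl}oxy)silane (both C7 epimers)
Conditions: TIPSOTf (1.3 equiv), 2,6-lutidine (2.5 equiv), CH2Cl2, −78 → −20 °C
Reagents that add atoms: triisopropylsilyl trifluoromethanesulfonate, CC(C)[Si](OS(=O)(=O)C(F)(F)F)(C(C)C)C(C)C
Why: Lutidine-buffered O-silylation with a silyl triflate keeps the acid-labile alkoxyalkynyl carbinol away from protic acid (no Meyer–Schuster rearrangement), and the bulky silyl ether prevents ketene capture by the alcohol and later silyl migration to the neighbouring phenol.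

Step 4
Reactants: 8 3-ethoxycyclobut-2-en-1-one
Product: 9 3-(prop-2-en-1-yloxy)cyclobut-2-en-1-one
Conditions: allyl alcohol (solvent), TsOH·H2O (2 mol%), rt, EtOH stripped under reduced pressure (repeated)
Reagents that add atoms: allyl alcohol, C=CCO
Why: Acid-catalysed addition–elimination at C3 of the vinylogous ester (vinylogous transesterification), driven by excess allyl alcohol and removal of ethanol, at a temperature well below that of electrocyclic ring opening.

Step 5
Reactants: 7 triisopropyl({3-methoxy-1-[(1R,6R)-4-(4-methylpent-3-en-1-yl)-6-phenylcyclohex-3-en-1-yl]prop-2-yn-1-yl}oxy)silane; 9 3-(prop-2-en-1-yloxy)cyclobut-2-en-1-one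
Product: 14 5-(allyloxy)-3-methoxy-2-{[(1R,6R)-4-(4-methylpent-3-en-1-yl)-6-phenylcyclohex-3-en-1-yl][(triisopropylsilyl)oxy]methyl}phenol, via vinylketene 10 (not isolated), via vinylcyclobutenone 11 (not isolated), via dienylketene 12 (not isolated), via cyclohexadienone 13 (not isolated)
Conditions: 9 (2 equiv), toluene (0.5 M), sealed tube, 80 → 110 °C; then K2CO3, MeOH, rt
Reagents that add atoms: none
Why: Thermal four-electron electrocyclic opening of 9 gives vinylketene 10, whose ketene C=C adds [2+2] to the electron-rich alkyne of 7, the alkyne carbon remote from OMe bonding to the ketene carbonyl carbon (C1′–C6′) and the OMe-bearing carbon to the ketene α-carbon (C2′–C3′), giving 11. Reversible four-electron opening of 11 to dienylketene 12 and six-electron electrocyclisation (C5′–C6′) give dienone 13, which tautomerises to phenol 14. This is the Danheiser benzannulation of a cyclobutenone with an alkoxyalkyne, a reaction class that also accepts 3-oxygenated cyclobutenones. Ring A closes by a thermally allowed disrotatory 6π electrocyclisation of the cis-dienylketene followed by enolisation, with no ionic or radical intermediate, so the side-chain alkenes and the allyl group should remain spectators. No lasting stereocentre is created: the sp3 ring carbon of 11 is destroyed on ring opening, and C1, C6 and the silyloxy carbinol carbon are untouched. The step needs regioselectivity in the [2+2] event, secured by the polarisation of the ynol ether (OMe ends ortho and O-allyl para to C1′), and chemoselectivity for the alkyne over the three alkenes, secured by its much higher nucleophilicity; the methyl ynol ether has no β-hydrogen for retro-ene loss, and the K2CO3/MeOH treatment returns any phenol acylated by excess ketene.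

Step 6
Reactants: 14 5-(allyloxy)-3-methoxy-2-{[(1R,6R)-4-(4-methylpent-3-en-1-yl)-6-phenylcyclohex-3-en-1-yl][(triisopropylsilyl)oxy]methyl}phenol
Product: 15 {[2,4-bis(allyloxy)-6-methoxyphenyl][(1R,6R)-4-(4-methylpent-3-en-1-yl)-6-phenylcyclohex-3-en-1-yl]methoxy}triisopropylsilane
Conditions: allyl bromide (1.5 equiv), K2CO3 (2 equiv), DMF, rt
Reagents that add atoms: allyl bromide, C=CCBr
Why: Williamson O-allylation of the phenoxide caps the C6′ phenol so that the benzylic alcohol freed in the next step cannot ionise through an ortho-quinone methide, and it leaves two identical allyl ethers for a single final deprotection.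

Step 7
Reactants: 15 {[2,4-bis(allyloxy)-6-methoxyphenyl][(1R,6R)-4-(4-methylpent-3-en-1-yl)-6-phenylcyclohex-3-en-1-yl]methoxy}triisopropylsilane
Product: 16 [2,4-bis(allyloxy)-6-methoxyphenyl][(1R,6R)-4-(4-methylpent-3-en-1-yl)-6-phenylcyclohex-3-en-1-yl]methanol (both C7 epimers)
Conditions: Bu4NF (2 equiv), THF, rt → 45 °C; chromatography on Et3N-deactivated silica
Reagents that add atoms: none
Why: Fluoride-induced Si–O cleavage under basic, non-acidic conditions should free the electron-rich benzylic alcohol without ionising it.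

Step 8
Reactants: 16 [2,4-bis(allyloxy)-6-methoxyphenyl][(1R,6R)-4-(4-methylpent-3-en-1-yl)-6-phenylcyclohex-3-en-1-yl]methanol
Product: 17 [2,4-bis(allyloxy)-6-methoxyphenyl][(1R,6R)-4-(4-methylpent-3-en-1-yl)-6-phenylcyclohex-3-en-1-yl]methanone
Conditions: Dess–Martin periodinane (1.5 equiv), NaHCO3 (5 equiv), CH2Cl2, 0 °C → rt
Reagents that add atoms: none
Why: Buffered Dess–Martin oxidation of the secondary benzylic alcohol removes the arbitrary C7 centre; C1, now α to the carbonyl, already has the thermodynamically preferred trans (diequatorial) arrangement and should not epimerise.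

Step 9
Reactants: 17 [2,4-bis(allyloxy)-6-methoxyphenyl][(1R,6R)-4-(4-methylpent-3-en-1-yl)-6-phenylcyclohex-3-en-1-yl]methanone
Product: 18 (2,4-dihydroxy-6-methoxyphenyl)[(1R,6R)-4-(4-methylpent-3-en-1-yl)-6-phenylcyclohex-3-en-1-yl]methanone
Conditions: Pd(PPh3)4 (5 mol%), morpholine (10 equiv), THF, rt; dilute aq. citric acid work-up
Reagents that add atoms: none
Why: Tsuji–Trost-type deallylation, in which zerovalent palladium ionises both aryl allyl ethers to π-allylpalladium species that morpholine intercepts, under conditions that should leave the methyl ether, the ketone, both alkenes and the stereocentres untouched.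

**Compound list**

1 | (E)-cinnamaldehyde | O=C/C=C/c1ccccc1 | starting material
2 | myrcene | C=CC(=C)CCC=C(C)C | starting material
3 | (1R,6R)-4-(4-methylpent-3-en-1-yl)-6-phenylcyclohex-3-ene-1-carbaldehyde | O=C[C@@H]1CC=C(CCC=C(C)C)C[C@H]1c1ccccc1 | intermediate
4 | chloroacetaldehyde dimethyl acetal | COC(CCl)OC | starting material
5 | lithium methoxyacetylide | [Li]C#COC | intermediate
6 | 3-methoxy-1-[(1R,6R)-4-(4-methylpent-3-en-1-yl)-6-phenylcyclohex-3-en-1-yl]prop-2-yn-1-ol (C7 epimer mixture) | COC#CC(O)[C@@H]1CC=C(CCC=C(C)C)C[C@H]1c1ccccc1 | intermediate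
7 | triisopropyl({3-methoxy-1-[(1R,6R)-4-(4-methylpent-3-en-1-yl)-6-phenylcyclohex-3-en-1-yl]prop-2-yn-1-yl}oxy)silane (C7 epimer mixture) | COC#CC(O[Si](C(C)C)(C(C)C)C(C)C)[C@@H]1CC=C(CCC=C(C)C)C[C@H]1c1ccccc1 | intermediate
8 | 3-ethoxycyclobut-2-en-1-one | CCOC1=CC(=O)C1 | starting material
9 | 3-(prop-2-en-1-yloxy)cyclobut-2-en-1-one | C=CCOC1=CC(=O)C1 | intermediate
10 | 3-(allyloxy)buta-1,3-dien-1-one (vinylketene) | O=C=CC(=C)OCC=C | intermediate
11 | 4-[1-(allyloxy)ethenyl]-3-methoxy-2-{[(1R,6R)-4-(4-methylpent-3-en-1-yl)-6-phenylcyclohex-3-en-1-yl][(triisopropylsilyl)oxy]methyl}cyclobut-2-en-1-one (ring C4 and C7 unassigned) | COC1=C(C(O[Si](C(C)C)(C(C)C)C(C)C)[C@@H]2CC=C(CCC=C(C)C)C[C@H]2c2ccccc2)C(=O)C1C(=C)OCC=C | intermediate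
12 | 5-(allyloxy)-3-methoxy-2-{[(1R,6R)-4-(4-methylpent-3-en-1-yl)-6-phenylcyclohex-3-en-1-yl][(triisopropylsilyl)oxy]methyl}hexa-1,3,5-trien-1-one (ketene carbon and alkoxyvinyl group cis across C3=C4) | O=C=C(C(O[Si](C(C)C)(C(C)C)C(C)C)[C@@H]1CC=C(CCC=C(C)C)C[C@H]1c1ccccc1)/C(OC)=C\C(=C)OCC=C | intermediate
13 | 5-(allyloxy)-3-methoxy-2-{[(1R,6R)-4-(4-methylpent-3-en-1-yl)-6-phenylcyclohex-3-en-1-yl][(triisopropylsilyl)oxy]methyl}cyclohexa-2,4-dien-1-one | COC1=C(C(O[Si](C(C)C)(C(C)C)C(C)C)[C@@H]2CC=C(CCC=C(C)C)C[C@H]2c2ccccc2)C(=O)CC(OCC=C)=C1 | intermediate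
14 | 5-(allyloxy)-3-methoxy-2-{[(1R,6R)-4-(4-methylpent-3-en-1-yl)-6-phenylcyclohex-3-en-1-yl][(triisopropylsilyl)oxy]methyl}phenol (C7 epimer mixture) | COc1cc(OCC=C)cc(O)c1C(O[Si](C(C)C)(C(C)C)C(C)C)[C@@H]1CC=C(CCC=C(C)C)C[C@H]1c1ccccc1 | intermediate
15 | {[2,4-bis(allyloxy)-6-methoxyphenyl][(1R,6R)-4-(4-methylpent-3-en-1-yl)-6-phenylcyclohex-3-en-1-yl]methoxy}triisopropylsilane (C7 epimer mixture) | COc1cc(OCC=C)cc(OCC=C)c1C(O[Si](C(C)C)(C(C)C)C(C)C)[C@@H]1CC=C(CCC=C(C)C)C[C@H]1c1ccccc1 | intermediate
16 | [2,4-bis(allyloxy)-6-methoxyphenyl][(1R,6R)-4-(4-methylpent-3-en-1-yl)-6-phenylcyclohex-3-en-1-yl]methanol (C7 epimer mixture) | COc1cc(OCC=C)cc(OCC=C)c1C(O)[C@@H]1CC=C(CCC=C(C)C)C[C@H]1c1ccccc1 | intermediate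
17 | [2,4-bis(allyloxy)-6-methoxyphenyl][(1R,6R)-4-(4-methylpent-3-en-1-yl)-6-phenylcyclohex-3-en-1-yl]methanone | COc1cc(OCC=C)cc(OCC=C)c1C(=O)[C@@H]1CC=C(CCC=C(C)C)C[C@H]1c1ccccc1 | intermediate
18 | (2,4-dihydroxy-6-methoxyphenyl)[(1R,6R)-4-(4-methylpent-3-en-1-yl)-6-phenylcyclohex-3-en-1-yl]methanone | COc1cc(O)cc(O)c1C(=O)[C@@H]1CC=C(CCC=C(C)C)C[C@H]1c1ccccc1 | target

**Step count and risks**

Total steps: 9. Longest linear sequence: 8 steps (steps 1, 2, 3, 5, 6, 7, 8, 9); step 4 is a one-step side branch.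

Risk 1, step 5. The vinylogous-ester-stabilised cyclobutenone may open too slowly, or the hindered, branched alkyne terminus may capture the vinylketene too slowly. Ketene dimerisation, thermal decay of the ynol ether or loss of silanol from the ortho-hydroxybenzylic ether would then compete. In that case ring A would be brought in preformed and joined through C7–C1′. The fallback sets out from aldehyde 3. Commercial 5-methoxyresorcinol is monosilylated (TIPSCl, imidazole, DMF) to 3-methoxy-5-[(triisopropylsilyl)oxy]phenol F1 and protected (MOMCl, iPr2NEt, CH2Cl2) as 1-methoxy-3-(methoxymethoxy)-5-[(triisopropylsilyl)oxy]benzene F2. Directed ortho-lithiation (n-BuLi, THF, 0 °C) should occur between OMe and OMOM, the silyl ether blocking the other site, to give {2-methoxy-6-(methoxymethoxy)-4-[(triisopropylsilyl)oxy]phenyl}lithium F3. Addition of F3 to 3 at −78 °C gives [2-methoxy-6-(methoxymethoxy)-4-(triisopropylsilyloxy)phenyl][(1R,6R)-4-(4-methylpent-3-en-1-yl)-6-phenylcyclohex-3-en-1-yl]methanol F4. Buffered Dess–Martin oxidation gives the corresponding methanone F5, and Bu4NF gives [4-hydroxy-2-methoxy-6-(methoxymethoxy)phenyl][(1R,6R)-4-(4-methylpent-3-en-1-yl)-6-phenylcyclohex-3-en-1-yl]methanone F6. Dilute HCl in MeOH at 40 °C then removes the methoxymethyl group, and the fallback comes back to the route at target 18.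

Risk 2, step 1. Cycloaddition of the β-aryl iminium ion with an unactivated acyclic diene may be sluggish, or facial discrimination may be insufficient. The two ring stereocentres would then be set under auxiliary control. The fallback sets out from myrcene 2. The dienophile is (4R)-4-benzyl-3-[(2E)-3-phenylprop-2-enoyl]-1,3-oxazolidin-2-one F7, made from cinnamoyl chloride and lithiated (R)-4-benzyl-1,3-oxazolidin-2-one. With Et2AlCl (1.4 equiv, CH2Cl2, −30 → 0 °C) the chelated s-cis imide should add the diene anti to the benzyl group to give (4R)-4-benzyl-3-{[(1R,6R)-4-(4-methylpent-3-en-1-yl)-6-phenylcyclohex-3-en-1-yl]carbonyl}-1,3-oxazolidin-2-one F8. LiBH4 (THF, MeOH, 0 °C) releases [(1R,6R)-4-(4-methylpent-3-en-1-yl)-6-phenylcyclohex-3-en-1-yl]methanol F9, and Dess–Martin oxidation comes back to the route at aldehyde 3.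

Risk 3, step 4. Hydrolysis, ring opening or oligomerisation of the strained vinylogous ester may overtake the acid-catalysed exchange, or the exchange may stall. The ethyl group would then be removed and the allyl group introduced in separate operations. The fallback sets out from 8. Hydrolysis (dilute aq. HCl, 0 °C → rt) gives 3-hydroxycyclobut-2-en-1-one F10, the enol form of cyclobutane-1,3-dione. Its acidic enol is O-allylated under Mitsunobu conditions (allyl alcohol, PPh3, diisopropyl azodicarboxylate, THF, 0 °C), and the fallback comes back to the route at 9.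

Further compounds
F1 | step 5 | 3-methoxy-5-[(triisopropylsilyl)oxy]phenol | COc1cc(O)cc(O[Si](C(C)C)(C(C)C)C(C)C)c1
F2 | step 5 | 1-methoxy-3-(methoxymethoxy)-5-[(triisopropylsilyl)oxy]benzene | COCOc1cc(OC)cc(O[Si](C(C)C)(C(C)C)C(C)C)c1
F3 | step 5 | {2-methoxy-6-(methoxymethoxy)-4-[(triisopropylsilyl)oxy]phenyl}lithium | [Li]c1c(OC)cc(O[Si](C(C)C)(C(C)C)C(C)C)cc1OCOC
F4 | step 5 | [2-methoxy-6-(methoxymethoxy)-4-(triisopropylsilyloxy)phenyl][(1R,6R)-4-(4-methylpent-3-en-1-yl)-6-phenylcyclohex-3-en-1-yl]methanol (C7 epimer mixture) | COCOc1cc(O[Si](C(C)C)(C(C)C)C(C)C)cc(OC)c1C(O)[C@@H]1CC=C(CCC=C(C)C)C[C@H]1c1ccccc1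
F5 | step 5 | [2-methoxy-6-(methoxymethoxy)-4-(triisopropylsilyloxy)phenyl][(1R,6R)-4-(4-methylpent-3-en-1-yl)-6-phenylcyclohex-3-en-1-yl]methanone | COCOc1cc(O[Si](C(C)C)(C(C)C)C(C)C)cc(OC)c1C(=O)[C@@H]1CC=C(CCC=C(C)C)C[C@H]1c1ccccc1
F6 | step 5 | [4-hydroxy-2-methoxy-6-(methoxymethoxy)phenyl][(1R,6R)-4-(4-methylpent-3-en-1-yl)-6-phenylcyclohex-3-en-1-yl]methanone | COCOc1cc(O)cc(OC)c1C(=O)[C@@H]1CC=C(CCC=C(C)C)C[C@H]1c1ccccc1
F7 | step 1 | (4R)-4-benzyl-3-[(2E)-3-phenylprop-2-enoyl]-1,3-oxazolidin-2-one | O=C1OC[C@@H](Cc2ccccc2)N1C(=O)/C=C/c1ccccc1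
F8 | step 1 | (4R)-4-benzyl-3-{[(1R,6R)-4-(4-methylpent-3-en-1-yl)-6-phenylcyclohex-3-en-1-yl]carbonyl}-1,3-oxazolidin-2-one | O=C1OC[C@@H](Cc2ccccc2)N1C(=O)[C@@H]1CC=C(CCC=C(C)C)C[C@H]1c1ccccc1
F9 | step 1 | [(1R,6R)-4-(4-methylpent-3-en-1-yl)-6-phenylcyclohex-3-en-1-yl]methanol | OC[C@@H]1CC=C(CCC=C(C)C)C[C@H]1c1ccccc1
F10 | step 4 | 3-hydroxycyclobut-2-en-1-one | O=C1CC(O)=C1
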